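## Retrosynthetic overview

1. Ring letters: the upper unit has rings A (benzo), C (pyran) and B (4-hydroxyphenyl). The lower unit has rings D (phloroglucinol-type benzo), F (pyran) and E (4-hydroxyphenyl). The last operation is hydrogenolysis of six benzyl ethers.
2. Ring F is opened at O1–C2 and taken to a higher oxidation level. Its precursor is an acyclic, locally achiral (Z)-α-benzyloxy "retro-chalcone" (ring D–CH=C(OBn)–CO–ring E, free OH on C8a). This is cut at C3=C4 (Claisen–Schmidt) into a ring-D salicylaldehyde and an α-benzyloxyacetophenone.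
3. Enabling feature: in ring F, C2 lies between O1 and the para-oxygenated ring E, C3 bears oxygen, and C4 hangs on C4a of electron-rich ring D, ortho to C8a–O1. The six atoms O1–C2–C3–C4–C4a–C8a are therefore a fully reduced 3-oxygenated flavylium (1-benzopyrylium) ring: closure of C8a–OH onto C2=O aromatises by loss of water, and the flat cation can be dearomatised stereoselectively by hydride, proton, hydride.
4. The 4→6 linkage is fixed by symmetry. The ring-D phenol carries its only free OH para to the interflavan carbon, so its two ortho CH positions are equivalent and formylation gives one aldehyde.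
5. Order of ring formation: ring C first, ring F last. Ring C comes from an enantioselective o-quinone methide/4-benzyloxystyrene [4+2] that sets upper C2 and C4 cis; its precursor comes from a directed-metalation aryllithium and a salicylaldehyde.

Key step: step 8

The sense of induction of the two chiral acids (steps 3 and 8) is not assigned in advance. The enantiomer of each acid is chosen by trial, and nothing else in the route depends on which it proves to be.

## Route

Step 1
Reactants: 1 3,5-bis(benzyloxy)phenol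
Product: 2 [3,5-bis(benzyloxy)phenoxy]triisopropylsilane
Conditions: i-Pr3SiCl, imidazole, DMF, rt
Reagents that add atoms: chlorotriisopropylsilane, CC(C)[Si](Cl)(C(C)C)C(C)C
Why: Imidazole-promoted silyl ether formation on the only free phenol installs a bulky, non-coordinating group that steers the later lithiation and marks the oxygen that becomes O1 of ring F.

Step 2
Reactants: 2 [3,5-bis(benzyloxy)phenoxy]triisopropylsilane; 3 4-(benzyloxy)-2-hydroxybenzaldehyde
Product: 6 (±)-[4-(benzyloxy)-2-hydroxyphenyl][2,6-bis(benzyloxy)-4-(triisopropylsilyloxy)phenyl]methanol, via aryllithium 4 (not isolated), via sodium phenolate 5 (not isolated)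
Conditions: 2, n-BuLi, THF, 0 °C; separately 3, NaH, THF, 0 °C; combine at −78 °C to rt; H2O quench
Reagents that add atoms: none
Why: Directed ortho-metalation takes place at the carbon flanked by the two coordinating benzyloxy groups (the positions next to the bulky silyloxy group are shielded), and the aryllithium adds 1,2 to the aldehyde whose acidic phenol is masked as its sodium salt; the racemic carbinol centre is erased in step 3.

Step 3
Reactants: 6 (±)-[4-(benzyloxy)-2-hydroxyphenyl][2,6-bis(benzyloxy)-4-(triisopropylsilyloxy)phenyl]methanol; 7 1-(benzyloxy)-4-ethenylbenzene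
Product: 9 (2S,4S)-7-(benzyloxy)-2-[4-(benzyloxy)phenyl]-4-[2,6-bis(benzyloxy)-4-(triisopropylsilyloxy)phenyl]chromane, via o-quinone methide 8 (not isolated)
Conditions: 7 (3 equiv), 3,3'-bis(2,4,6-triisopropylphenyl)-5,5',6,6',7,7',8,8'-octahydro-1,1'-binaphthalene-2,2'-diyl N-(trifluoromethanesulfonyl)phosphoramidate (5 mol %, of the enantiomeric series that gives (2S,4S)-9), 4 Å MS, CH2Cl2, −40 °C
Reagents that add atoms: none
Why: Brønsted-acid-catalysed dehydration of an o-hydroxybenzhydrol to the (E)-o-quinone methide and inverse-electron-demand hetero-Diels–Alder reaction with a styrene is a known reaction type; the endo transition state places both aryl groups cis (2,4-cis), and the chiral anion hydrogen-bonded to the quinone methide oxygen selects the face that gives (2S,4S).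

Step 4
Reactants: 9 (2S,4S)-7-(benzyloxy)-2-[4-(benzyloxy)phenyl]-4-[2,6-bis(benzyloxy)-4-(triisopropylsilyloxy)phenyl]chromane
Product: 10 3,5-bis(benzyloxy)-4-{(2S,4S)-7-(benzyloxy)-2-[4-(benzyloxy)phenyl]chroman-4-yl}phenol
Conditions: Bu4NF, THF, 0 °C; H2O work-up
Reagents that add atoms: none
Why: Fluoride-induced desilylation cleaves only the aryl silyl ether and frees the one phenol that is para to the interflavan carbon, while benzyl ethers and both stereocentres are inert.

Step 5
Reactants: 10 3,5-bis(benzyloxy)-4-{(2S,4S)-7-(benzyloxy)-2-[4-(benzyloxy)phenyl]chroman-4-yl}phenol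
Product: 11 4,6-bis(benzyloxy)-5-{(2S,4S)-7-(benzyloxy)-2-[4-(benzyloxy)phenyl]chroman-4-yl}-2-hydroxybenzaldehyde
Conditions: MgCl2, Et3N, paraformaldehyde, THF, reflux; dilute HCl work-up
Reagents that add atoms: paraformaldehyde (as formaldehyde), C=O
Why: The magnesium-mediated ortho-formylation of phenols (Casnati–Skattebøl reaction) reacts only ortho to the free OH, and because the two ortho CH positions are interconverted by rotation about the C4–aryl bond a single aldehyde results, which fixes the 4→6 connectivity.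

Step 6
Reactants: 12 2-(benzyloxy)-N-methoxy-N-methylacetamide; 13 [4-(benzyloxy)phenyl]magnesium bromide
Product: 14 2-(benzyloxy)-1-[4-(benzyloxy)phenyl]ethan-1-one
Conditions: THF, 0 °C; 1 M HCl quench
Reagents that add atoms: none
Why: The Weinreb ketone synthesis stops cleanly at the ketone stage and tolerates both benzyl ethers.

Step 7
Reactants: 11 4,6-bis(benzyloxy)-5-{(2S,4S)-7-(benzyloxy)-2-[4-(benzyloxy)phenyl]chroman-4-yl}-2-hydroxybenzaldehyde; 14 2-(benzyloxy)-1-[4-(benzyloxy)phenyl]ethan-1-one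
Product: 15 (Z)-2-(benzyloxy)-1-[4-(benzyloxy)phenyl]-3-[4,6-bis(benzyloxy)-5-{(2S,4S)-7-(benzyloxy)-2-[4-(benzyloxy)phenyl]chroman-4-yl}-2-hydroxyphenyl]prop-2-en-1-one
Conditions: KOH, EtOH/THF, 40 °C; neutralise with AcOH
Reagents that add atoms: none
Why: Claisen–Schmidt condensation of an α-alkoxyacetophenone with a salicylaldehyde is the known route to α-alkoxychalcones, and dehydration gives the thermodynamic (Z)-alkene with ring D trans to the aroyl group.

Step 8
Reactants: 15 (Z)-2-(benzyloxy)-1-[4-(benzyloxy)phenyl]-3-[4,6-bis(benzyloxy)-5-{(2S,4S)-7-(benzyloxy)-2-[4-(benzyloxy)phenyl]chroman-4-yl}-2-hydroxyphenyl]prop-2-en-1-one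
Product: 19 (2R,3R)-3,5,7-tris(benzyloxy)-2-[4-(benzyloxy)phenyl]-6-{(2S,4S)-7-(benzyloxy)-2-[4-(benzyloxy)phenyl]chroman-4-yl}chromane, via flavylium ion 16 (not isolated), via 4H-chromene 17 (not isolated), via oxocarbenium ion 18 (not isolated)
Conditions: 3,3'-bis(2,4,6-triisopropylphenyl)-1,1'-binaphthalene-2,2'-diyl hydrogen phosphate (10 mol %, the enantiomer found to give (2R,3R)-19), diethyl 2,6-dimethyl-1,4-dihydropyridine-3,5-dicarboxylate (2.4 equiv), 5 Å MS, toluene, argon, 0 °C to rt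
Reagents that add atoms: none
Why: Proposed new method: the chiral phosphoric acid protonates the push–pull enone of 15, which makes rotation about C3–C4 easy, so that the hydroxyl on C8a adds to the C2 carbonyl (6-exo-trig) and loss of water gives the flat, aromatic 3-benzyloxyflavylium ion 16 as an ion pair with the chiral phosphate. The Hantzsch ester transfers hydride to C4 (giving 4H-chromene 17), the acid protonates the enol ether at C3 (giving the 2-aryl oxocarbenium ion 18), and a second hydride goes to C2, so that one operation closes ring F, dearomatises it and creates both of its stereocentres. The closest known reaction types are the phosphoric acid/Hantzsch ester cascade transfer hydrogenation of 2,3-disubstituted quinolines (1,4-hydride addition, enamine protonation, 1,2-hydride addition) and the chiral-anion-controlled 1,4-reduction of 1-benzopyrylium ions made in situ from 2-hydroxychalcone-type precursors; new is the full reduction of the oxygen heterocycle bearing a 3-alkoxy group. C3 is controlled by the catalyst, in the protonation of 17 or, since 17 and 18 interconvert, by dynamic kinetic selection of one configuration at C3 in the last hydride transfer within the chiral ion pair. C2 is controlled by C3: A(1,2) strain with the coplanar ring E holds the 3-benzyloxy group pseudoaxial in 18 and hydride enters anti to it (axial attack, polar Felkin–Anh), which places H-2 trans and ring E cis to the benzyloxy group. The step needs regiocontrol (4→6 and not 4→8) and chemoselectivity: the only free hydroxyl is the one on C8a, para to the interflavan carbon C6, and the weak acid used in catalytic amount leaves ring C, the interflavan bond and the benzyl ethers alone.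

Step 9
Reactants: 19 (2R,3R)-3,5,7-tris(benzyloxy)-2-[4-(benzyloxy)phenyl]-6-{(2S,4S)-7-(benzyloxy)-2-[4-(benzyloxy)phenyl]chroman-4-yl}chromane
Product: 20 (2R,3R)-2-(4-hydroxyphenyl)-6-[(2S,4S)-7-hydroxy-2-(4-hydroxyphenyl)chroman-4-yl]chromane-3,5,7-triol
Conditions: H2 (1 atm), Pd(OH)2/C, THF/MeOH 1:1, rt
Reagents that add atoms: none
Why: Hydrogenolysis of all six benzyl ethers under neutral conditions is standard for benzylated flavan-3-ol oligomers and should leave the four stereocentres and the cyclic benzylic C2–O1 bonds untouched.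

## Compound list

1 | 3,5-bis(benzyloxy)phenol | Oc1cc(OCc2ccccc2)cc(OCc2ccccc2)c1 | starting material
2 | [3,5-bis(benzyloxy)phenoxy]triisopropylsilane | CC(C)[Si](Oc1cc(OCc2ccccc2)cc(OCc2ccccc2)c1)(C(C)C)C(C)C | intermediate
3 | 4-(benzyloxy)-2-hydroxybenzaldehyde | O=Cc1ccc(OCc2ccccc2)cc1O | starting material
4 | 2,6-bis(benzyloxy)-4-(triisopropylsilyloxy)phenyllithium | [Li]c1c(OCc2ccccc2)cc(O[Si](C(C)C)(C(C)C)C(C)C)cc1OCc1ccccc1 | intermediate
5 | sodium 5-(benzyloxy)-2-formylphenolate | [Na+].[O-]c1cc(OCc2ccccc2)ccc1C=O | intermediate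
6 | (±)-[4-(benzyloxy)-2-hydroxyphenyl][2,6-bis(benzyloxy)-4-(triisopropylsilyloxy)phenyl]methanol | OC(c1ccc(OCc2ccccc2)cc1O)c1c(OCc2ccccc2)cc(O[Si](C(C)C)(C(C)C)C(C)C)cc1OCc1ccccc1 | intermediate
7 | 1-(benzyloxy)-4-ethenylbenzene (4-benzyloxystyrene) | C=Cc1ccc(OCc2ccccc2)cc1 | starting material
8 | (6E)-3-(benzyloxy)-6-{[2,6-bis(benzyloxy)-4-(triisopropylsilyloxy)phenyl]methylidene}cyclohexa-2,4-dien-1-one | C(c1ccccc1)Oc1cc(O[Si](C(C)C)(C(C)C)C(C)C)cc(OCc2ccccc2)c1/C=C1/C(=O)C=C(OCc2ccccc2)C=C1 | intermediate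
9 | (2S,4S)-7-(benzyloxy)-2-[4-(benzyloxy)phenyl]-4-[2,6-bis(benzyloxy)-4-(triisopropylsilyloxy)phenyl]chromane (2,4-cis) | c5ccccc5COc1ccc([C@@H]2C[C@H](c3c(OCc5ccccc5)cc(O[Si](C(C)C)(C(C)C)C(C)C)cc3OCc5ccccc5)c3ccc(OCc5ccccc5)cc3O2)cc1 | intermediate
10 | 3,5-bis(benzyloxy)-4-{(2S,4S)-7-(benzyloxy)-2-[4-(benzyloxy)phenyl]chroman-4-yl}phenol | c5ccccc5COc1ccc([C@@H]2C[C@H](c3c(OCc5ccccc5)cc(O)cc3OCc5ccccc5)c3ccc(OCc5ccccc5)cc3O2)cc1 | intermediate
11 | 4,6-bis(benzyloxy)-5-{(2S,4S)-7-(benzyloxy)-2-[4-(benzyloxy)phenyl]chroman-4-yl}-2-hydroxybenzaldehyde | c5ccccc5COc1ccc([C@@H]2C[C@H](c3c(OCc5ccccc5)cc(O)c(C=O)c3OCc5ccccc5)c3ccc(OCc5ccccc5)cc3O2)cc1 | intermediate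
12 | 2-(benzyloxy)-N-methoxy-N-methylacetamide | CON(C)C(=O)COCc1ccccc1 | starting material
13 | [4-(benzyloxy)phenyl]magnesium bromide | Br[Mg]c1ccc(OCc2ccccc2)cc1 | starting material
14 | 2-(benzyloxy)-1-[4-(benzyloxy)phenyl]ethan-1-one | O=C(COCc1ccccc1)c1ccc(OCc2ccccc2)cc1 | intermediate
15 | (Z)-2-(benzyloxy)-1-[4-(benzyloxy)phenyl]-3-[4,6-bis(benzyloxy)-5-{(2S,4S)-7-(benzyloxy)-2-[4-(benzyloxy)phenyl]chroman-4-yl}-2-hydroxyphenyl]prop-2-en-1-one | c5ccccc5COc1ccc([C@@H]2C[C@H](c3c(OCc5ccccc5)cc(O)c(/C=C(/C(=O)c6ccc(OCc5ccccc5)cc6)OCc5ccccc5)c3OCc5ccccc5)c3ccc(OCc5ccccc5)cc3O2)cc1 | intermediate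
16 | 3,5,7-tris(benzyloxy)-2-[4-(benzyloxy)phenyl]-6-{(2S,4S)-7-(benzyloxy)-2-[4-(benzyloxy)phenyl]chroman-4-yl}chromenylium ion (cation shown; the counter-ion is the catalyst phosphate) | c5ccccc5COc1ccc([C@@H]2C[C@H](c3c(OCc5ccccc5)cc4[o+]c(-c6ccc(OCc5ccccc5)cc6)c(OCc5ccccc5)cc4c3OCc5ccccc5)c3ccc(OCc5ccccc5)cc3O2)cc1 | intermediate
17 | 3,5,7-tris(benzyloxy)-2-[4-(benzyloxy)phenyl]-6-{(2S,4S)-7-(benzyloxy)-2-[4-(benzyloxy)phenyl]chroman-4-yl}-4H-chromene | c5ccccc5COc1ccc([C@@H]2C[C@H](c3c(OCc5ccccc5)cc4OC(c6ccc(OCc5ccccc5)cc6)=C(OCc5ccccc5)Cc4c3OCc5ccccc5)c3ccc(OCc5ccccc5)cc3O2)cc1 | intermediate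
18 | (3R)-3,5,7-tris(benzyloxy)-2-[4-(benzyloxy)phenyl]-6-{(2S,4S)-7-(benzyloxy)-2-[4-(benzyloxy)phenyl]chroman-4-yl}-3,4-dihydrochromenylium ion (cation shown; the counter-ion is the catalyst phosphate) | c5ccccc5COc1ccc([C@@H]2C[C@H](c3c(OCc5ccccc5)cc4c(c3OCc5ccccc5)C[C@@H](OCc5ccccc5)C(c3ccc(OCc5ccccc5)cc3)=[O+]4)c3ccc(OCc5ccccc5)cc3O2)cc1 | intermediate
19 | (2R,3R)-3,5,7-tris(benzyloxy)-2-[4-(benzyloxy)phenyl]-6-{(2S,4S)-7-(benzyloxy)-2-[4-(benzyloxy)phenyl]chroman-4-yl}chromane | c5ccccc5COc1ccc([C@@H]2C[C@H](c3c(OCc5ccccc5)cc4c(c3OCc5ccccc5)C[C@@H](OCc5ccccc5)[C@@H](c3ccc(OCc5ccccc5)cc3)O4)c3ccc(OCc5ccccc5)cc3O2)cc1 | intermediate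
20 | (2R,3R)-2-(4-hydroxyphenyl)-6-[(2S,4S)-7-hydroxy-2-(4-hydroxyphenyl)chroman-4-yl]chromane-3,5,7-triol | Oc1ccc([C@@H]2C[C@H](c3c(O)cc4c(c3O)C[C@@H](O)[C@@H](c3ccc(O)cc3)O4)c3ccc(O)cc3O2)cc1 | target

## Step count and risks

Total step count: 9. Longest linear sequence: 8 (steps 1–5 and 7–9).

**Step 8.** The chiral anion may give weak facial control in the protonation and hydride transfers, or the cascade may stall after the first hydride transfer.
- The fallback uses known chemistry only, sets out from phenol 10 and comes back at target 20.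
- 4-(Benzyloxy)benzaldehyde is treated with vinylmagnesium bromide to give 1-[4-(benzyloxy)phenyl]prop-2-en-1-ol F1, which MnO2 oxidises to 1-[4-(benzyloxy)phenyl]prop-2-en-1-one F2.
- Sc(OTf)3-catalysed Friedel–Crafts conjugate addition of 10 to F2 and acid-catalysed cyclodehydration (p-TsOH, toluene, 4 Å MS) give the 3-unsubstituted 5,7-bis(benzyloxy)-2-aryl-6-flavanyl-4H-chromene F3.
- Sharpless asymmetric dihydroxylation of its enol ether double bond gives the ring-opened (R)-α-hydroxy ketone F4. The conditions are OsO4, hydroquinidine 1,4-phthalazinediyl diether, N-methylmorpholine N-oxide and acetone/water; ferricyanide is avoided because a phenol is liberated.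
- Reductive cycloetherification (Et3SiH, BF3·OEt2, CH2Cl2, −78 to −20 °C) closes ring F with hydride entering anti to the C3 oxygen and gives the 2,3-cis penta-O-benzyl flavan-3-ol F5.
- Hydrogenolysis as in step 9 gives 20.

**Step 3.** The benzhydryl cation may self-alkylate the electron-rich ring D, and enantiofacial discrimination may be low because ring D, with two ortho substituents, is twisted out of the quinone methide plane.
- The fallback sets out from silyl ether 2 (lithiated to 4 as in step 2) and comes back at 9.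
- 7-Hydroxy-4H-chromen-4-one is benzylated (BnBr, K2CO3, DMF) to 7-(benzyloxy)-4H-chromen-4-one F6.
- Conjugate addition of [4-(benzyloxy)phenyl]boronic acid gives (2S)-7-(benzyloxy)-2-[4-(benzyloxy)phenyl]chroman-4-one F7. The catalyst is Pd(OCOCF3)2 with enantiopure 4-tert-butyl-2-(pyridin-2-yl)-4,5-dihydrooxazole, using the enantiomer that delivers 2S.
- Aryllithium 4, transmetalated with CeCl3 to suppress enolisation and ring opening, adds to the ketone to give the tertiary 4-aryl-flavan-4-ol F8.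
- Ionic hydrogenation (Et3SiH, CF3CO2H, CH2Cl2, −40 °C) with axial hydride delivery at C4 leaves ring D equatorial, cis to the C2 aryl group, and gives 9.

**Step 7.** Aldol addition may be sluggish and retro-aldol cleavage may compete, because the phenoxide-bearing, doubly alkoxy-substituted aldehyde is a poor electrophile in base.
- The fallback sets out from 11 and 14 and comes back at 15.
- The two are condensed under anhydrous acid (HCl gas, EtOAc, 0 °C). The enol of 14 attacks the protonated aldehyde, and the equilibrium is drained by precipitation of the aromatic 3-benzyloxyflavylium chloride F9.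
- Stirring F9 with aqueous NaOAc in MeCN hydrates C2 and opens the ring to chalcone 15.

## Further compounds

F1 | step 8 | 1-[4-(benzyloxy)phenyl]prop-2-en-1-ol (racemic) | C=CC(O)c1ccc(OCc2ccccc2)cc1
F2 | step 8 | 1-[4-(benzyloxy)phenyl]prop-2-en-1-one | C=CC(=O)c1ccc(OCc2ccccc2)cc1
F3 | step 8 | 5,7-bis(benzyloxy)-2-[4-(benzyloxy)phenyl]-6-{(2S,4S)-7-(benzyloxy)-2-[4-(benzyloxy)phenyl]chroman-4-yl}-4H-chromene | c5ccccc5COc1ccc([C@@H]2C[C@H](c3c(OCc5ccccc5)cc4OC(c6ccc(OCc5ccccc5)cc6)=CCc4c3OCc5ccccc5)c3ccc(OCc5ccccc5)cc3O2)cc1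
F4 | step 8 | (2R)-1-[4-(benzyloxy)phenyl]-3-[4,6-bis(benzyloxy)-5-{(2S,4S)-7-(benzyloxy)-2-[4-(benzyloxy)phenyl]chroman-4-yl}-2-hydroxyphenyl]-2-hydroxypropan-1-one | c5ccccc5COc1ccc([C@@H]2C[C@H](c3c(OCc5ccccc5)cc(O)c(C[C@@H](O)C(=O)c6ccc(OCc5ccccc5)cc6)c3OCc5ccccc5)c3ccc(OCc5ccccc5)cc3O2)cc1
F5 | step 8 | (2R,3R)-5,7-bis(benzyloxy)-2-[4-(benzyloxy)phenyl]-6-{(2S,4S)-7-(benzyloxy)-2-[4-(benzyloxy)phenyl]chroman-4-yl}chroman-3-ol | c5ccccc5COc1ccc([C@@H]2C[C@H](c3c(OCc5ccccc5)cc4c(c3OCc5ccccc5)C[C@@H](O)[C@@H](c3ccc(OCc5ccccc5)cc3)O4)c3ccc(OCc5ccccc5)cc3O2)cc1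
F6 | step 3 | 7-(benzyloxy)-4H-chromen-4-one | O=c1ccoc2cc(OCc3ccccc3)ccc12
F7 | step 3 | (2S)-7-(benzyloxy)-2-[4-(benzyloxy)phenyl]chroman-4-one | c5ccccc5COc1ccc([C@@H]2CC(=O)c3ccc(OCc5ccccc5)cc3O2)cc1
F8 | step 3 | (2S)-7-(benzyloxy)-2-[4-(benzyloxy)phenyl]-4-[2,6-bis(benzyloxy)-4-(triisopropylsilyloxy)phenyl]chroman-4-ol (C4 epimers) | c5ccccc5COc1ccc([C@@H]2CC(O)(c3c(OCc5ccccc5)cc(O[Si](C(C)C)(C(C)C)C(C)C)cc3OCc5ccccc5)c3ccc(OCc5ccccc5)cc3O2)cc1
F9 | step 7 | 3,5,7-tris(benzyloxy)-2-[4-(benzyloxy)phenyl]-6-{(2S,4S)-7-(benzyloxy)-2-[4-(benzyloxy)phenyl]chroman-4-yl}chromenylium chloride | [Cl-].c5ccccc5COc1ccc([C@@H]2C[C@H](c3c(OCc5ccccc5)cc4[o+]c(-c6ccc(OCc5ccccc5)cc6)c(OCc5ccccc5)cc4c3OCc5ccccc5)c3ccc(OCc5ccccc5)cc3O2)cc1
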